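## Retrosynthetic overview

- The target is a linear hexamer: ring A (a 2-butanoyl-4,4-dimethyl dienone, the acylfilicinic ring), then rings B, C, D and E (four 3,5-linked butyrylphloroglucinols), then ring F (the C-methylated butyrylphloroglucinol), joined by five CH2 bridges. Each ArCH2–Ar bond is cut as an o-quinone methide (from a phenolic Mannich base) plus a carbon nucleophile, and ring A is attached last.
- The pentamer F–E–D–C–B comes from the ring F Mannich base and two copies of the symmetric dimer methylenebis(butyrylphloroglucinol), used in excess. Rings B to F are bought as phloroglucinol and 2-methylphloroglucinol, so ring A is the only ring the route forms.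
- Ring A is cut at C2–C3 (the butanoyl-bearing carbon to the enol carbon next to the gem-dimethyl carbon) and at C5–C6. In the forward sense this is a one-pot dianion acylation followed by Claisen ring closure from heptane-2,4-dione and dimethyl 2,2-dimethylmalonate.
- Enabling feature: ring A is an enolised cyclohexane-1,3,5-trione. C2 is the central carbon of a β-diketone (C1 and the butanoyl C=O), so it is a nucleophile. C3 is a carboxyl-level carbon on the quaternary C4, so in the open chain it is a non-enolisable ester that can neither aromatise nor close by an aldol path.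

Key step: step 1

Assumption: the target has no stereocentre and ring A is drawn as one enol tautomer of a freely equilibrating triketone system, so no stereocontrol is needed; heptane-2,4-dione, dimethyl 2,2-dimethylmalonate, 2-methylbenzene-1,3,5-triol and N,N,N',N'-tetramethylmethanediamine are taken as catalogue compounds.

## Route

Step 1
Reactants: 1 heptane-2,4-dione; 2 dimethyl 2,2-dimethylmalonate
Product: 4 2-butanoyl-3,5-dihydroxy-4,4-dimethylcyclohexa-2,5-dien-1-one (butyrylfilicinic acid, ring A), via triketo ester 3 (not isolated)
Conditions: LiN(iPr)2 (3.1 equiv), THF, 0 °C, 30 min; 2 (1.0 equiv), 0 °C to rt, then reflux; 1 M HCl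
Reagents that add atoms: dimethyl 2,2-dimethylmalonate (2), COC(=O)C(C)(C)C(=O)OC
Why: LiN(iPr)2 should convert 1 into its 1,3-dianion by removing the C3 proton and then, kinetically, a proton of the unhindered C1 methyl group; the terminal carbanion, by far the more nucleophilic site, attacks one ester group of the non-enolisable diester 2 (γ-acylation of a β-diketone dianion by an ester) to give the triketo ester 3 as its dienolate, the third equivalent of base taking up the new acidic C4 proton of 3. On warming, the enolate carbon C6 of 3 (between the C5 and C7 carbonyls) adds to the C1 ester carbonyl and methoxide leaves, a Claisen (Dieckmann-type) condensation of the kind by which 3,5,7-triketo esters give acylphloroglucinols, here held at the dienone stage because C2 of 3 is quaternary. Ring A is closed in the 6-exo-trig mode, allowed by the Baldwin rules for the delocalised enolate and helped by the gem-dimethyl group (Thorpe–Ingold effect). No stereocentre is formed. The step needs site selectivity in dianion formation (secured by the kinetic preference of methyl over methylene for the second deprotonation), C- over O-acylation in the ring closure (an enol lactone from O-attack would be reopened by the LiOMe present, while the C-acylated product leaves the equilibrium as a doubly stabilised dianion) and no aldol closure to a resorcylate (excluded because C2 of 3 carries no hydrogen and the C3 ketone is held as an enolate). Because the first bond is made at the terminal carbon, the bond that closes the ring is necessarily the one between the butanoyl-bearing C2 and the enol carbon C3 of ring A.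

Step 2
Reactants: 5 2-methylbenzene-1,3,5-triol (2-methylphloroglucinol); 6 butanoyl chloride
Product: 7 1-(2,4,6-trihydroxy-3-methylphenyl)butan-1-one (ring F monomer)
Conditions: 6 (1.0 equiv), AlCl3 (3 equiv), PhNO2, rt to 60 °C; ice/HCl
Reagents that add atoms: butanoyl chloride (6), CCCC(=O)Cl
Why: Friedel–Crafts C-acylation of the electron-rich triol, in which the two free ring positions of 5 are equivalent and the first acyl group, hydrogen-bonded to its flanking hydroxyls, deactivates the ring against a second acylation.

Step 3
Reactants: 8 benzene-1,3,5-triol (phloroglucinol); 6 butanoyl chloride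
Product: 9 1-(2,4,6-trihydroxyphenyl)butan-1-one (butyrylphloroglucinol)
Conditions: 6 (1.0 equiv), AlCl3 (3 equiv), PhNO2, rt to 60 °C; ice/HCl
Reagents that add atoms: butanoyl chloride (6), CCCC(=O)Cl
Why: Friedel–Crafts mono-C-acylation of phloroglucinol, whose three positions are equivalent and whose monoacyl product is deactivated toward further acylation.

Step 4
Reactants: 9 1-(2,4,6-trihydroxyphenyl)butan-1-one (2.5 equiv per formaldehyde); 10 formaldehyde
Product: 13 bis(3-butanoyl-2,4,6-trihydroxyphenyl)methane (symmetric dimer), via hydroxymethyl ketone 11 (not isolated), via quinone methide 12 (not isolated)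
Conditions: 37% aq. HCHO (0.4 equiv), 1 M aq. NaOH, 0 °C, 15 min; then 1 M HCl
Reagents that add atoms: formaldehyde (10), C=O
Why: Base-mediated phenol–formaldehyde condensation (Lederer–Manasse hydroxymethylation to 11, loss of hydroxide to 12, then Michael addition of a second phenolate of 9), in which the excess of 9 and the short time at 0 °C should hold the reaction at the dimer.

Step 5
Reactants: 7 1-(2,4,6-trihydroxy-3-methylphenyl)butan-1-one; 14 N,N,N',N'-tetramethylmethanediamine
Product: 15 1-{3-[(dimethylamino)methyl]-2,4,6-trihydroxy-5-methylphenyl}butan-1-one (ring F Mannich base)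
Conditions: 14 (1.1 equiv), THF, 0 °C to rt
Reagents that add atoms: N,N,N',N'-tetramethylmethanediamine (14), CN(C)CN(C)C
Why: Phenolic Mannich aminomethylation with a preformed aminal, in which the acidic phenol protonates 14 and the released iminium ion attacks the only free ring position of 7, the low temperature keeping the Mannich base from alkylating unreacted 7.

Step 6
Reactants: 15 ring F Mannich base; 13 bis(3-butanoyl-2,4,6-trihydroxyphenyl)methane (4 equiv)
Product: 17 linear trimer F–E–D (ring F joined through CH2 at its C5 to C3 of butyrylphloroglucinol ring E, whose C5 is joined through CH2 to C3 of butyrylphloroglucinol ring D; C5 of ring D is a free ring CH), via quinone methide 16 (not isolated)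
Conditions: 13 (4 equiv), 1,4-dioxane, 80 °C, N2 sweep
Reagents that add atoms: bis(3-butanoyl-2,4,6-trihydroxyphenyl)methane (13), CCCC(=O)c1c(O)cc(O)c(Cc2c(O)cc(O)c(C(=O)CCC)c2O)c1O
Why: Thermal retro-Mannich loss of dimethylamine from the ammonium phenoxide form of 15 should give the o-quinone methide 16, which is trapped by Friedel–Crafts-type Michael addition of a free ring carbon of 13; the excess of the two-ended dimer suppresses alkylation at both ends and the nitrogen sweep removes the amine so that the medium stays non-basic.

Step 7
Reactants: 17 linear trimer F–E–D; 14 N,N,N',N'-tetramethylmethanediamine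
Product: 18 trimer Mannich base (17 with CH2NMe2 at C5 of ring D)
Conditions: 14 (1.1 equiv), THF, 0 °C to rt
Reagents that add atoms: N,N,N',N'-tetramethylmethanediamine (14), CN(C)CN(C)C
Why: Mannich aminomethylation at the single remaining aromatic CH of 17 (C5 of ring D), all other ring positions being substituted.

Step 8
Reactants: 18 trimer Mannich base; 13 bis(3-butanoyl-2,4,6-trihydroxyphenyl)methane (4 equiv)
Product: 20 linear pentamer F–E–D–C–B (17 extended through CH2 bridges by two further 3,5-linked butyrylphloroglucinol rings C and B; C5 of ring B is the one free ring CH), via quinone methide 19 (not isolated)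
Conditions: 13 (4 equiv), 1,4-dioxane, 80 °C, N2 sweep
Reagents that add atoms: bis(3-butanoyl-2,4,6-trihydroxyphenyl)methane (13), CCCC(=O)c1c(O)cc(O)c(Cc2c(O)cc(O)c(C(=O)CCC)c2O)c1O
Why: The same retro-Mannich and Michael sequence as in step 6, in which the o-quinone methide 19 on ring D is taken up by one end of the excess dimer 13 and the unreacted dimer is recovered.

Step 9
Reactants: 20 linear pentamer F–E–D–C–B; 14 N,N,N',N'-tetramethylmethanediamine
Product: 21 pentamer Mannich base (20 with CH2NMe2 at C5 of ring B)
Conditions: 14 (1.1 equiv), THF/DMF, 0 °C to rt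
Reagents that add atoms: N,N,N',N'-tetramethylmethanediamine (14), CN(C)CN(C)C
Why: Mannich aminomethylation at the only unsubstituted aromatic carbon of 20 (C5 of ring B).

Step 10
Reactants: 21 pentamer Mannich base; 4 butyrylfilicinic acid (2 equiv)
Product: 23 target hexamer A–B–C–D–E–F, via quinone methide 22 (not isolated)
Conditions: 4 (2 equiv), 1,4-dioxane, 60 °C, N2 sweep
Reagents that add atoms: 2-butanoyl-3,5-dihydroxy-4,4-dimethylcyclohexa-2,5-dien-1-one (4), CCCC(=O)C1=C(O)C(C)(C)C(O)=CC1=O
Why: The vinylogous acid 4 should protonate the amine of 21, dimethylamine leaves to give the o-quinone methide 22, and the enolate of 4 adds through C6, its only unsubstituted ring carbon (Michael addition of a cyclic 1,3-dicarbonyl compound to an o-quinone methide), C-alkylation being the thermodynamic outcome.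

## Compound list

1 | heptane-2,4-dione | CCCC(=O)CC(C)=O | starting material
2 | dimethyl 2,2-dimethylmalonate | COC(=O)C(C)(C)C(=O)OC | starting material
3 | methyl 2,2-dimethyl-3,5,7-trioxodecanoate (triketo ester, formed in the flask) | CCCC(=O)CC(=O)CC(=O)C(C)(C)C(=O)OC | intermediate
4 | 2-butanoyl-3,5-dihydroxy-4,4-dimethylcyclohexa-2,5-dien-1-one (butyrylfilicinic acid, ring A) | CCCC(=O)C1=C(O)C(C)(C)C(O)=CC1=O | intermediate
5 | 2-methylbenzene-1,3,5-triol | Cc1c(O)cc(O)cc1O | starting material
6 | butanoyl chloride | CCCC(=O)Cl | starting material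
7 | 1-(2,4,6-trihydroxy-3-methylphenyl)butan-1-one | CCCC(=O)c1c(O)cc(O)c(C)c1O | intermediate
8 | benzene-1,3,5-triol | Oc1cc(O)cc(O)c1 | starting material
9 | 1-(2,4,6-trihydroxyphenyl)butan-1-one | CCCC(=O)c1c(O)cc(O)cc1O | intermediate
10 | formaldehyde (37% aqueous solution) | C=O | starting material
11 | 1-[2,4,6-trihydroxy-3-(hydroxymethyl)phenyl]butan-1-one (formed in the flask) | CCCC(=O)c1c(O)cc(O)c(CO)c1O | intermediate
12 | 4-butanoyl-3,5-dihydroxy-6-methylidenecyclohexa-2,4-dien-1-one (o-quinone methide, formed in the flask) | CCCC(=O)C1=C(O)C(=C)C(=O)C=C1O | intermediate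
13 | bis(3-butanoyl-2,4,6-trihydroxyphenyl)methane | CCCC(=O)c1c(O)cc(O)c(Cc2c(O)cc(O)c(C(=O)CCC)c2O)c1O | intermediate
14 | N,N,N',N'-tetramethylmethanediamine | CN(C)CN(C)C | starting material
15 | 1-{3-[(dimethylamino)methyl]-2,4,6-trihydroxy-5-methylphenyl}butan-1-one | CCCC(=O)c1c(O)c(C)c(O)c(CN(C)C)c1O | intermediate
16 | 4-butanoyl-3,5-dihydroxy-2-methyl-6-methylidenecyclohexa-2,4-dien-1-one (o-quinone methide of ring F, formed in the flask) | CCCC(=O)C1=C(O)C(=C)C(=O)C(C)=C1O | intermediate
17 | linear trimer F–E–D with a free CH at C5 of ring D | CCCC(=O)c1c(O)c(C)c(O)c(Cc2c(O)c(Cc3c(O)cc(O)c(C(=O)CCC)c3O)c(O)c(C(=O)CCC)c2O)c1O | intermediate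
18 | trimer Mannich base (CH2NMe2 at C5 of ring D) | CCCC(=O)c1c(O)c(C)c(O)c(Cc2c(O)c(Cc3c(O)c(CN(C)C)c(O)c(C(=O)CCC)c3O)c(O)c(C(=O)CCC)c2O)c1O | intermediate
19 | trimer o-quinone methide (ring D as 6-methylidene dienone, formed in the flask) | CCCC(=O)c1c(O)c(C)c(O)c(Cc2c(O)c(CC3=C(O)C(=C)C(=O)C(C(=O)CCC)=C3O)c(O)c(C(=O)CCC)c2O)c1O | intermediate
20 | linear pentamer F–E–D–C–B with a free CH at C5 of ring B | CCCC(=O)c1c(O)c(C)c(O)c(Cc2c(O)c(Cc3c(O)c(Cc4c(O)c(Cc5c(O)cc(O)c(C(=O)CCC)c5O)c(O)c(C(=O)CCC)c4O)c(O)c(C(=O)CCC)c3O)c(O)c(C(=O)CCC)c2O)c1O | intermediate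
21 | pentamer Mannich base (CH2NMe2 at C5 of ring B) | CCCC(=O)c1c(O)c(C)c(O)c(Cc2c(O)c(Cc3c(O)c(Cc4c(O)c(Cc5c(O)c(CN(C)C)c(O)c(C(=O)CCC)c5O)c(O)c(C(=O)CCC)c4O)c(O)c(C(=O)CCC)c3O)c(O)c(C(=O)CCC)c2O)c1O | intermediate
22 | pentamer o-quinone methide (ring B as 6-methylidene dienone, formed in the flask) | CCCC(=O)c1c(O)c(C)c(O)c(Cc2c(O)c(Cc3c(O)c(Cc4c(O)c(CC5=C(O)C(=C)C(=O)C(C(=O)CCC)=C5O)c(O)c(C(=O)CCC)c4O)c(O)c(C(=O)CCC)c3O)c(O)c(C(=O)CCC)c2O)c1O | intermediate
23 | target hexamer (CNP0309827.0) | CCCC(=O)C1=C(O)C(C)(C)C(O)=C(Cc2c(O)c(Cc3c(O)c(Cc4c(O)c(Cc5c(O)c(Cc6c(O)c(C)c(O)c(C(=O)CCC)c6O)c(O)c(C(=O)CCC)c5O)c(O)c(C(=O)CCC)c4O)c(O)c(C(=O)CCC)c3O)c(O)c(C(=O)CCC)c2O)C1=O | target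

## Step count and risks

Total step count: 10. Longest linear sequence: 7 steps (steps 3, 4, 6, 7, 8, 9, 10 from phloroglucinol; equally steps 2, 5, 6, 7, 8, 9, 10 from 2-methylphloroglucinol).

Steps most likely to fail:

1. Step 1. The second deprotonation of 1 may not be site-selective (C1 methyl against C5 methylene), the dianion may attack both ester groups of 2, or the ring may close through oxygen or stall on the hindered ester. Fallback: set out from 9 (made in step 3) and make ring A by dearomatising C-methylation instead of ring construction. MeI (2.2 equiv) with NaOMe in MeOH at 0 °C to rt should put two methyl groups on one unsubstituted ring carbon of the phenolate (geminal C-alkylation) and return the route at 4. No new compound arises on this way (F0).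

2. Step 8. Release of the quinone methide from the large, poorly soluble 18 may need a temperature at which the two-ended dimer 13 is alkylated at both ends or the existing methylene bridges redistribute (retro-Friedel–Crafts exchange, the so-called rottlerone change). Fallback: set out from 18 and grow the chain one ring at a time with the small, soluble monomer 9 in large excess. Heating 18 with 9 (10 equiv) in 1,4-dioxane should give the linear tetramer F–E–D–C F1. Aminomethylation of its single free ring CH with 14 should give the tetramer Mannich base F2. Heating F2 with 9 again, through the tetramer o-quinone methide F3 formed in the flask, should come back to the route at 20.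

3. Step 10. The A–B methylene bridge is the most labile in the molecule (ring A leaves as a stabilised enolate), so the bridge may exchange or 21 may homocouple while the quinone methide is being released. Fallback: reverse the roles of the partners, setting out from 4 and using 20 directly, so that step 9 and compound 21 are bypassed. Aminomethylation of 4 at C6 with 14 (THF, 0 °C) should give the betaine Mannich base of ring A F4. With AcOH at rt to 40 °C this loses dimethylamine to the 6-methylidene triketone F5, formed in the flask. The free C5 of ring B of 20 adds to it in a Friedel–Crafts-type Michael addition, the way acylphloroglucinols are joined to alkylidene cyclic triketones, and the route is rejoined at 23.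

Further compounds
F0 | step 1 | none | none
F1 | step 8 | linear tetramer F–E–D–C with a free CH at C5 of ring C | CCCC(=O)c1c(O)c(C)c(O)c(Cc2c(O)c(Cc3c(O)c(Cc4c(O)cc(O)c(C(=O)CCC)c4O)c(O)c(C(=O)CCC)c3O)c(O)c(C(=O)CCC)c2O)c1O
F2 | step 8 | tetramer Mannich base (CH2NMe2 at C5 of ring C) | CCCC(=O)c1c(O)c(C)c(O)c(Cc2c(O)c(Cc3c(O)c(Cc4c(O)c(CN(C)C)c(O)c(C(=O)CCC)c4O)c(O)c(C(=O)CCC)c3O)c(O)c(C(=O)CCC)c2O)c1O
F3 | step 8 | tetramer o-quinone methide (ring C as 6-methylidene dienone) | CCCC(=O)c1c(O)c(C)c(O)c(Cc2c(O)c(Cc3c(O)c(CC4=C(O)C(=C)C(=O)C(C(=O)CCC)=C4O)c(O)c(C(=O)CCC)c3O)c(O)c(C(=O)CCC)c2O)c1O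
F4 | step 10 | 2-butanoyl-6-[(dimethylamino)methyl]-3,5-dihydroxy-4,4-dimethylcyclohexa-2,5-dien-1-one (Mannich base of ring A) | CCCC(=O)C1=C(O)C(C)(C)C(O)=C(CN(C)C)C1=O
F5 | step 10 | 2-butanoyl-3-hydroxy-4,4-dimethyl-6-methylidenecyclohex-2-ene-1,5-dione | CCCC(=O)C1=C(O)C(C)(C)C(=O)C(=C)C1=O
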